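## Retrosynthetic overview

1. Target ⇐ lactone ester 23 by hydroxide opening of a temporary cis-fused C6–O–C12 γ-lactone and fluoride desilylation; 23 ⇐ 22 by SeO2 hydroxylation at C15; 22 ⇐ hydroxy lactone 15 + side-chain acid 20 (ester at C8–O).
2. 15 ⇐ allenyl aldehyde 12 + CO2: a zerovalent-nickel carboxylative cyclisation forms the C6–C7 ring bond and the C11–C12 bond in one operation. C7, the β-carbon of the new acrylic acid, is the nucleophile toward the aldehyde carbon C6 (polarity-reversed, homoenolate-type union).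
3. 12 ⇐ ester 9 by enantioselective Ireland–Claisen rearrangement (C5–C10 bond, quaternary C10), then half-reduction.
4. 9 ⇐ allenyl dienol 7 + 3-methylbut-3-enoic acid; 7 ⇐ 3-(trimethylsilyl)propynal by asymmetric propargylation (C8), carboalumination and Crabbé homologation; 20 ⇐ asymmetric Morita–Baylis–Hillman reaction.
5. Ring order: the cyclohexane is the only carbocycle (step 8); the γ-lactone closes in the same pot and is opened in the last step.

Assumption: core atoms carry elemane-type labels (C10 quaternary, C5–C10 ring, C11–C13 acrylic acid, C15 the CH2OH carbon), and the free γ-hydroxy acid is taken to be isolable when kept cold at pH 5 or above, since acid recloses the lactone.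

Assumption: the catalyst antipodes named in steps 1, 6 and 9 follow the reported sense of induction for simple aldehydes and allyl esters; if a substrate responds in the opposite sense, the mirror-image catalyst is used.

## Route

Step 1
Reactants: 1 3-(trimethylsilyl)prop-2-ynal; 2 allenylboronic acid pinacol ester
Product: 3 (3S)-1-(trimethylsilyl)hexa-1,5-diyn-3-ol
Conditions: (S)-3,3′-bis(2,4,6-triisopropylphenyl)-1,1′-binaphthyl-2,2′-diyl hydrogen phosphate (5 mol%), PhMe, −20 °C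
Reagents that add atoms: none
Why: Chiral-phosphoric-acid-catalysed asymmetric propargylation (SE2′ addition of the allenylboronate through a six-membered chair transition state); the acid blocks one aldehyde face and sets C8 as S.

Step 2
Reactants: 3 (3S)-1-(trimethylsilyl)hexa-1,5-diyn-3-ol
Product: 4 (3S)-3-(triethylsilyloxy)-1-(trimethylsilyl)hexa-1,5-diyne
Conditions: Et3SiCl, imidazole, CH2Cl2, 0 → 23 °C
Reagents that add atoms: chlorotriethylsilane CC[Si](Cl)(CC)CC
Why: Standard silylation of a secondary alcohol; the TES ether survives the basic and organometallic steps and falls off in dilute acid in step 8.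

Step 3
Reactants: 4 (3S)-3-(triethylsilyloxy)-1-(trimethylsilyl)hexa-1,5-diyne
Product: 6 (2E,5S)-3-methyl-5-(triethylsilyloxy)hept-2-en-6-yn-1-ol, via C-silylated enynol 5 (not isolated)
Conditions: Me3Al (3 equiv), Cp2ZrCl2 (0.25 equiv), ClCH2CH2Cl, 23 °C; n-BuLi, then (CH2O)n, THF, −78 → 23 °C; aq. KNaC4H4O6; then K2CO3 (0.2 equiv), MeOH, 0 °C
Reagents that add atoms: trimethylaluminium C[Al](C)C; paraformaldehyde (as formaldehyde) C=O
Why: Negishi zirconium-catalysed carboalumination adds Me and Al syn across the terminal alkyne only (the silylated alkyne is inert), hydroxymethylation of the alkenylalanate gives the (E)-trisubstituted allylic alcohol, and K2CO3/MeOH removes the alkynyl TMS group.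

Step 4
Reactants: 6 (2E,5S)-3-methyl-5-(triethylsilyloxy)hept-2-en-6-yn-1-ol
Product: 7 (2E,5S)-3-methyl-5-(triethylsilyloxy)octa-2,6,7-trien-1-ol
Conditions: (CH2O)n, CuI (0.5 equiv), Cy2NH, 1,4-dioxane, 100 °C
Reagents that add atoms: paraformaldehyde (as formaldehyde) C=O
Why: Crabbé homologation (Mannich reaction to the propargylamine, then copper-mediated 1,5-hydride shift) turns the terminal alkyne into the terminal allene without touching C8.

Step 5
Reactants: 7 (2E,5S)-3-methyl-5-(triethylsilyloxy)octa-2,6,7-trien-1-ol; 8 3-methylbut-3-enoic acid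
Product: 9 (2E,5S)-3-methyl-5-(triethylsilyloxy)octa-2,6,7-trien-1-yl 3-methylbut-3-enoate
Conditions: DCC, 4-(dimethylamino)pyridine (5 mol%), CH2Cl2, 0 °C
Reagents that add atoms: none
Why: Steglich esterification of the primary allylic alcohol; low temperature and little DMAP keep the β,γ-unsaturated acid from moving into conjugation.

Step 6
Reactants: 9 (2E,5S)-3-methyl-5-(triethylsilyloxy)octa-2,6,7-trien-1-yl 3-methylbut-3-enoate
Product: 11 methyl (2R,3R,5S)-3-ethenyl-3-methyl-2-(prop-1-en-2-yl)-5-(triethylsilyloxy)octa-6,7-dienoate, via carboxylic acid 10 (not isolated)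
Conditions: (4S,5S)-2-bromo-4,5-diphenyl-1,3-bis[3,5-bis(trifluoromethyl)phenylsulfonyl]-1,3,2-diazaborolidine (1.3 equiv), Et3N, PhMe/hexane, −78 °C then 4 °C, 48 h; aq. work-up, sulfonamide filtered off; then Me3SiCHN2, MeOH/PhMe, 0 °C
Reagents that add atoms: (trimethylsilyl)diazomethane C[Si](C)(C)C=[N+]=[N-]
Why: Enantioselective Ireland–Claisen rearrangement through the chiral (E)-O-boron ketene acetal and a chair transition state on the (E)-allyl unit sets the relative configuration across the new C5–C10 bond (quaternary C10), the (S,S)-controller fixing both centres as R regardless of remote C8; the crude acid is methylated in the same operation.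

Step 7
Reactants: 11 methyl (2R,3R,5S)-3-ethenyl-3-methyl-2-(prop-1-en-2-yl)-5-(triethylsilyloxy)octa-6,7-dienoate
Product: 12 (2R,3R,5S)-3-ethenyl-3-methyl-2-(prop-1-en-2-yl)-5-(triethylsilyloxy)octa-6,7-dienal
Conditions: i-Bu2AlH (1.1 equiv), CH2Cl2, −78 °C; aq. KNaC4H4O6
Reagents that add atoms: none
Why: Half-reduction of a hindered α-branched ester stops at the tetrahedral aluminate at −78 °C, and the non-basic tartrate work-up spares the allylic α-centre C5.

Step 8
Reactants: 12 (2R,3R,5S)-3-ethenyl-3-methyl-2-(prop-1-en-2-yl)-5-(triethylsilyloxy)octa-6,7-dienal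
Product: 15 (3aR,4S,6R,7R,7aS)-6-ethenyl-4-hydroxy-6-methyl-3-methylidene-7-(prop-1-en-2-yl)hexahydro-1-benzofuran-2(3H)-one, via nickel alkoxide carboxylate chelate 13 (not isolated), via hydroxy acid 14 (not isolated)
Conditions: Ni(cod)2 (1.2 equiv), DBU (2.4 equiv), CO2 (1 atm), THF, 0 °C, 4 h; then 1 M HCl, THF, 23 °C
Reagents that add atoms: carbon dioxide O=C=O
Why: Proposed new method: zerovalent nickel either couples the internal allene π-bond with the tethered aldehyde (oxidative cyclisation to a cis-fused five-membered oxanickelacycle with an alkenyl–Ni bond at C11, into which CO2 inserts) or first couples the allene with CO2 to an allylnickel carboxylate that adds through C7 to the aldehyde, and both paths converge on chelate 13, so C7 reacts as the β-carbanion (homoenolate) of the new acrylic acid with the electrophilic aldehyde carbon; the metallacycle forces C6–O and C7–C11 cis (C6 S), and C11 goes anti to the C8 silyloxy group because the syn arrangement would place C11 or the nickel alkoxide 1,3-diaxial to the C5 isopropenyl or the C10 methyl; dilute HCl then closes the cis γ-lactone and cleaves the TES ether; the closest known reaction types are the intermolecular nickel-mediated allene/CO2/aldehyde coupling and the nickel-catalysed alkylative cyclisation of allenyl aldehydes with organozincs.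

Step 9
Reactants: 16 1,1,1,3,3,3-hexafluoropropan-2-yl acrylate; 17 (tert-butyldimethylsilyloxy)acetaldehyde
Product: 18 1,1,1,3,3,3-hexafluoropropan-2-yl (3R)-4-[(tert-butyldimethylsilyl)oxy]-3-hydroxy-2-methylidenebutanoate
Conditions: α-isocupreine (10 mol%), DMF, −55 °C
Reagents that add atoms: none
Why: Asymmetric Morita–Baylis–Hillman reaction of the activated acrylate; quinine-derived α-isocupreine, the pseudo-enantiomer of β-isocupreidine, gives the (3R) carbinol (CH2OTBS outranks the vinyl carbon, so the label is R).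

Step 10
Reactants: 18 1,1,1,3,3,3-hexafluoropropan-2-yl (3R)-4-[(tert-butyldimethylsilyl)oxy]-3-hydroxy-2-methylidenebutanoate
Product: 19 1,1,1,3,3,3-hexafluoropropan-2-yl (3R)-3,4-bis[(tert-butyldimethylsilyl)oxy]-2-methylidenebutanoate
Conditions: t-BuMe2SiOTf, 2,6-lutidine, CH2Cl2, −78 → 0 °C
Reagents that add atoms: tert-butyldimethylsilyl trifluoromethanesulfonate CC(C)(C)[Si](C)(C)OS(=O)(=O)C(F)(F)F
Why: Silyl triflate protection of the hindered allylic carbinol under non-nucleophilic base leaves the active ester and the stereocentre intact.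

Step 11
Reactants: 19 1,1,1,3,3,3-hexafluoropropan-2-yl (3R)-3,4-bis[(tert-butyldimethylsilyl)oxy]-2-methylidenebutanoate
Product: 20 (3R)-3,4-bis[(tert-butyldimethylsilyl)oxy]-2-methylidenebutanoic acid
Conditions: LiOH, THF/H2O, 0 °C; then 1 M HCl to pH 3
Reagents that add atoms: lithium hydroxide [Li+].[OH-]
Why: The hexafluoroisopropyl ester is an activated ester and saponifies within minutes at 0 °C, with no α-hydrogen to epimerise.

Step 12
Reactants: 15 (3aR,4S,6R,7R,7aS)-6-ethenyl-4-hydroxy-6-methyl-3-methylidene-7-(prop-1-en-2-yl)hexahydro-1-benzofuran-2(3H)-one; 20 (3R)-3,4-bis[(tert-butyldimethylsilyl)oxy]-2-methylidenebutanoic acid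
Product: 22 (3aR,4S,6R,7R,7aS)-6-ethenyl-6-methyl-3-methylidene-2-oxo-7-(prop-1-en-2-yl)octahydro-1-benzofuran-4-yl (3R)-3,4-bis[(tert-butyldimethylsilyl)oxy]-2-methylidenebutanoate, via mixed anhydride 21 (not isolated)
Conditions: 2,4,6-Cl3C6H2COCl, Et3N, THF, 23 °C; then 15, 4-(dimethylamino)pyridine, PhMe, 23 °C
Reagents that add atoms: none
Why: Yamaguchi esterification acylates the only free hydroxyl (C8–OH) with retention, while the lactone holds C6–O and C12 protected.

Step 13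
Reactants: 22 (3aR,4S,6R,7R,7aS)-6-ethenyl-6-methyl-3-methylidene-2-oxo-7-(prop-1-en-2-yl)octahydro-1-benzofuran-4-yl (3R)-3,4-bis[(tert-butyldimethylsilyl)oxy]-2-methylidenebutanoate
Product: 23 (3aR,4S,6R,7S,7aS)-6-ethenyl-7-(3-hydroxyprop-1-en-2-yl)-6-methyl-3-methylidene-2-oxooctahydro-1-benzofuran-4-yl (3R)-3,4-bis[(tert-butyldimethylsilyl)oxy]-2-methylidenebutanoate
Conditions: SeO2 (0.5 equiv), t-BuOOH, salicylic acid (10 mol%), CH2Cl2, 23 °C
Reagents that add atoms: tert-butyl hydroperoxide CC(C)(C)OO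
Why: SeO2 allylic oxidation (ene reaction, then [2,3]-shift) attacks the only electron-rich alkene carrying allylic hydrogens, and on a 1,1-disubstituted alkene the methyl reacts before the methine; the vinyl group has no allylic hydrogen and the two acrylate alkenes are deactivated.

Step 14
Reactants: 23 (3aR,4S,6R,7S,7aS)-6-ethenyl-7-(3-hydroxyprop-1-en-2-yl)-6-methyl-3-methylidene-2-oxooctahydro-1-benzofuran-4-yl (3R)-3,4-bis[(tert-butyldimethylsilyl)oxy]-2-methylidenebutanoate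
Product: 25 2-[(1S,2S,3S,4R,6S)-6-{[(3R)-3,4-dihydroxy-2-methylidenebutanoyl]oxy}-4-ethenyl-2-hydroxy-3-(3-hydroxyprop-1-en-2-yl)-4-methylcyclohexyl]prop-2-enoic acid, via lithium carboxylate 24 (not isolated)
Conditions: LiOH (1.2 equiv), THF/H2O, 0 °C; AcOH to pH 7; then Bu4NF, AcOH, THF, 23 °C; aq. NaH2PO4 (pH 5), 0 °C
Reagents that add atoms: lithium hydroxide [Li+].[OH-]
Why: Chemoselective saponification opens the γ-lactone, while the side-chain ester (secondary alkyl, α-branched, flanked by two TBS ethers) is far slower and the trans C6/C8 oxygens cannot exchange the acyl group; buffered fluoride then removes both TBS groups without closing the lactone.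

## Compound list

1 | 3-(trimethylsilyl)prop-2-ynal | C[Si](C)(C)C#CC=O | starting material
2 | allenylboronic acid pinacol ester | C=C=CB1OC(C)(C)C(C)(C)O1 | starting material
3 | (3S)-1-(trimethylsilyl)hexa-1,5-diyn-3-ol | C#CC[C@H](O)C#C[Si](C)(C)C | intermediate
4 | (3S)-3-(triethylsilyloxy)-1-(trimethylsilyl)hexa-1,5-diyne | C#CC[C@H](O[Si](CC)(CC)CC)C#C[Si](C)(C)C | intermediate
5 | (2E,5S)-3-methyl-5-(triethylsilyloxy)-7-(trimethylsilyl)hept-2-en-6-yn-1-ol | OC/C=C(\C)C[C@H](O[Si](CC)(CC)CC)C#C[Si](C)(C)C | intermediate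
6 | (2E,5S)-3-methyl-5-(triethylsilyloxy)hept-2-en-6-yn-1-ol | OC/C=C(\C)C[C@H](O[Si](CC)(CC)CC)C#C | intermediate
7 | (2E,5S)-3-methyl-5-(triethylsilyloxy)octa-2,6,7-trien-1-ol | OC/C=C(\C)C[C@H](O[Si](CC)(CC)CC)C=C=C | intermediate
8 | 3-methylbut-3-enoic acid | CC(=C)CC(=O)O | starting material
9 | (2E,5S)-3-methyl-5-(triethylsilyloxy)octa-2,6,7-trien-1-yl 3-methylbut-3-enoate | CC(=C)CC(=O)OC/C=C(\C)C[C@H](O[Si](CC)(CC)CC)C=C=C | intermediate
10 | (2R,3R,5S)-3-ethenyl-3-methyl-2-(prop-1-en-2-yl)-5-(triethylsilyloxy)octa-6,7-dienoic acid | C=C[C@@]([C@H](C(=O)O)C(C)=C)(C)C[C@H](O[Si](CC)(CC)CC)C=C=C | intermediate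
11 | methyl (2R,3R,5S)-3-ethenyl-3-methyl-2-(prop-1-en-2-yl)-5-(triethylsilyloxy)octa-6,7-dienoate | C=C[C@@]([C@H](C(=O)OC)C(C)=C)(C)C[C@H](O[Si](CC)(CC)CC)C=C=C | intermediate
12 | (2R,3R,5S)-3-ethenyl-3-methyl-2-(prop-1-en-2-yl)-5-(triethylsilyloxy)octa-6,7-dienal | C=C[C@@]([C@H](C=O)C(C)=C)(C)C[C@H](O[Si](CC)(CC)CC)C=C=C | intermediate
13 | divalent nickel chelate of 2-[(1S,2S,3R,4R,6S)-4-ethenyl-4-methyl-2-oxido-3-(prop-1-en-2-yl)-6-(triethylsilyloxy)cyclohexyl]prop-2-enoate (DBU ligands omitted) | C=C[C@@]1(C)C[C@H](O[Si](CC)(CC)CC)[C@@H](C(=C)C(=O)O[Ni]2)[C@@H](O2)[C@@H]1C(C)=C | intermediate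
14 | 2-[(1S,2S,3R,4R,6S)-4-ethenyl-2-hydroxy-4-methyl-3-(prop-1-en-2-yl)-6-(triethylsilyloxy)cyclohexyl]prop-2-enoic acid | C=C[C@@]1(C)C[C@H](O[Si](CC)(CC)CC)[C@@H](C(=C)C(=O)O)[C@@H](O)[C@@H]1C(C)=C | intermediate
15 | (3aR,4S,6R,7R,7aS)-6-ethenyl-4-hydroxy-6-methyl-3-methylidene-7-(prop-1-en-2-yl)hexahydro-1-benzofuran-2(3H)-one | C=C[C@@]1(C)C[C@H](O)[C@@H](C(=C)C(=O)O2)[C@@H]2[C@@H]1C(C)=C | intermediate
16 | 1,1,1,3,3,3-hexafluoropropan-2-yl acrylate | C=CC(=O)OC(C(F)(F)F)C(F)(F)F | starting material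
17 | (tert-butyldimethylsilyloxy)acetaldehyde | CC(C)(C)[Si](C)(C)OCC=O | starting material
18 | 1,1,1,3,3,3-hexafluoropropan-2-yl (3R)-4-[(tert-butyldimethylsilyl)oxy]-3-hydroxy-2-methylidenebutanoate | C=C(C(=O)OC(C(F)(F)F)C(F)(F)F)[C@@H](O)CO[Si](C)(C)C(C)(C)C | intermediate
19 | 1,1,1,3,3,3-hexafluoropropan-2-yl (3R)-3,4-bis[(tert-butyldimethylsilyl)oxy]-2-methylidenebutanoate | C=C(C(=O)OC(C(F)(F)F)C(F)(F)F)[C@@H](O[Si](C)(C)C(C)(C)C)CO[Si](C)(C)C(C)(C)C | intermediate
20 | (3R)-3,4-bis[(tert-butyldimethylsilyl)oxy]-2-methylidenebutanoic acid | C=C(C(=O)O)[C@@H](O[Si](C)(C)C(C)(C)C)CO[Si](C)(C)C(C)(C)C | intermediate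
21 | (3R)-3,4-bis[(tert-butyldimethylsilyl)oxy]-2-methylidenebutanoic 2,4,6-trichlorobenzoic anhydride | C=C(C(=O)OC(=O)c1c(Cl)cc(Cl)cc1Cl)[C@@H](O[Si](C)(C)C(C)(C)C)CO[Si](C)(C)C(C)(C)C | intermediate
22 | (3aR,4S,6R,7R,7aS)-6-ethenyl-6-methyl-3-methylidene-2-oxo-7-(prop-1-en-2-yl)octahydro-1-benzofuran-4-yl (3R)-3,4-bis[(tert-butyldimethylsilyl)oxy]-2-methylidenebutanoate | C=C[C@@]1(C)C[C@H](OC(=O)C(=C)[C@@H](O[Si](C)(C)C(C)(C)C)CO[Si](C)(C)C(C)(C)C)[C@@H](C(=C)C(=O)O2)[C@@H]2[C@@H]1C(C)=C | intermediate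
23 | (3aR,4S,6R,7S,7aS)-6-ethenyl-7-(3-hydroxyprop-1-en-2-yl)-6-methyl-3-methylidene-2-oxooctahydro-1-benzofuran-4-yl (3R)-3,4-bis[(tert-butyldimethylsilyl)oxy]-2-methylidenebutanoate | C=C[C@@]1(C)C[C@H](OC(=O)C(=C)[C@@H](O[Si](C)(C)C(C)(C)C)CO[Si](C)(C)C(C)(C)C)[C@@H](C(=C)C(=O)O2)[C@@H]2[C@@H]1C(=C)CO | intermediate
24 | lithium 2-[(1S,2S,3S,4R,6S)-6-{[(3R)-3,4-bis(tert-butyldimethylsilyloxy)-2-methylidenebutanoyl]oxy}-4-ethenyl-2-hydroxy-3-(3-hydroxyprop-1-en-2-yl)-4-methylcyclohexyl]prop-2-enoate | C=C[C@@]1(C)C[C@H](OC(=O)C(=C)[C@@H](O[Si](C)(C)C(C)(C)C)CO[Si](C)(C)C(C)(C)C)[C@@H](C(=C)C(=O)[O-])[C@@H](O)[C@@H]1C(=C)CO.[Li+] | intermediate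
25 | 2-[(1S,2S,3S,4R,6S)-6-{[(3R)-3,4-dihydroxy-2-methylidenebutanoyl]oxy}-4-ethenyl-2-hydroxy-3-(3-hydroxyprop-1-en-2-yl)-4-methylcyclohexyl]prop-2-enoic acid | C=C[C@@]1(C)C[C@H](OC(=O)C(=C)[C@@H](O)CO)[C@@H](C(=C)C(=O)O)[C@@H](O)[C@@H]1C(=C)CO | target

## Step count and risks

Total step count: 14. Longest linear sequence: 11 steps (steps 1–8, then 12, 13, 14); steps 9–11 make the side-chain acid.

Most likely to fail, first: step 8. The cyclisation is new, the aldehyde α-centre C5 could epimerise under DBU, and the C6 configuration rests on the metallacycle argument. The fallback sets out from 12 and comes back at 15. A copper-catalysed borylative allene–aldehyde cyclisation (B2pin2, CuCl, 1,3-bis(2,6-diisopropylphenyl)imidazol-2-ylidene, NaOt-Bu, MeOH, THF) puts boron on the central allene carbon and lets the allylcopper add through C7, giving the alkenyl boronate F1. Copper-catalysed carboxylation of the C11–B bond (same CuCl/carbene system, KOt-Bu, CO2, THF, 70 °C) followed by 1 M HCl gives 15 through 14.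

Second: step 13. SeO2 can over-oxidise to the enal, attack the C5 methine, or give a low yield on this crowded isopropenyl group. The fallback sets out from 22 and comes back at 23. Ene-type chlorination with Ca(OCl)2 and solid CO2 in CH2Cl2/H2O at 0 °C gives the allylic chloride F2. Silver-assisted hydrolysis (AgOTf, 2,6-lutidine, acetone/H2O) then gives 23; the 2-substituted allyl cation is symmetric, so no regioisomer can form.

Third: step 14. Hydroxide may also cleave the C8 ester, and the product recloses to the lactone in acid. The fallback sets out from 12 and comes back at 25, and never exposes the side-chain ester to hydroxide. The nickel/CO2 cyclisation is run as in step 8, but chelate 13 is quenched with allyl bromide in DMF to give the allyl ester F3. t-BuMe2SiOTf/2,6-lutidine gives the C6 silyl ether F4. Pyridinium p-toluenesulfonate in MeOH at 0 °C removes only the TES group to give the alcohol F5. Yamaguchi coupling with 20 gives the diester F6, and SeO2/t-BuOOH gives the allylic alcohol F7. Pd(PPh3)4 with morpholine, then Bu4NF/AcOH, release 25.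

## Further compounds

F1 | step 8 | (1S,2R,3R,5S,6S)-3-ethenyl-3-methyl-2-(prop-1-en-2-yl)-6-[1-(4,4,5,5-tetramethyl-1,3,2-dioxaborolan-2-yl)ethenyl]-5-(triethylsilyloxy)cyclohexan-1-ol | C=C[C@@]1(C)C[C@H](O[Si](CC)(CC)CC)[C@@H](C(=C)B2OC(C)(C)C(C)(C)O2)[C@@H](O)[C@@H]1C(C)=C
F2 | step 13 | (3aR,4S,6R,7S,7aS)-7-(3-chloroprop-1-en-2-yl)-6-ethenyl-6-methyl-3-methylidene-2-oxooctahydro-1-benzofuran-4-yl (3R)-3,4-bis[(tert-butyldimethylsilyl)oxy]-2-methylidenebutanoate | C=C[C@@]1(C)C[C@H](OC(=O)C(=C)[C@@H](O[Si](C)(C)C(C)(C)C)CO[Si](C)(C)C(C)(C)C)[C@@H](C(=C)C(=O)O2)[C@@H]2[C@@H]1C(=C)CCl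
F3 | step 14 | prop-2-en-1-yl 2-[(1S,2S,3R,4R,6S)-4-ethenyl-2-hydroxy-4-methyl-3-(prop-1-en-2-yl)-6-(triethylsilyloxy)cyclohexyl]prop-2-enoate | C=C[C@@]1(C)C[C@H](O[Si](CC)(CC)CC)[C@@H](C(=C)C(=O)OCC=C)[C@@H](O)[C@@H]1C(C)=C
F4 | step 14 | prop-2-en-1-yl 2-[(1R,2S,3R,4R,6S)-2-(tert-butyldimethylsilyloxy)-4-ethenyl-4-methyl-3-(prop-1-en-2-yl)-6-(triethylsilyloxy)cyclohexyl]prop-2-enoate | C=C[C@@]1(C)C[C@H](O[Si](CC)(CC)CC)[C@@H](C(=C)C(=O)OCC=C)[C@@H](O[Si](C)(C)C(C)(C)C)[C@@H]1C(C)=C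
F5 | step 14 | prop-2-en-1-yl 2-[(1R,2S,3R,4R,6S)-2-(tert-butyldimethylsilyloxy)-4-ethenyl-6-hydroxy-4-methyl-3-(prop-1-en-2-yl)cyclohexyl]prop-2-enoate | C=C[C@@]1(C)C[C@H](O)[C@@H](C(=C)C(=O)OCC=C)[C@@H](O[Si](C)(C)C(C)(C)C)[C@@H]1C(C)=C
F6 | step 14 | (1S,2R,3S,4R,5R)-3-[(tert-butyldimethylsilyl)oxy]-5-ethenyl-5-methyl-2-[3-oxo-3-(prop-2-en-1-yloxy)prop-1-en-2-yl]-4-(prop-1-en-2-yl)cyclohexyl (3R)-3,4-bis[(tert-butyldimethylsilyl)oxy]-2-methylidenebutanoate | C=C[C@@]1(C)C[C@H](OC(=O)C(=C)[C@@H](O[Si](C)(C)C(C)(C)C)CO[Si](C)(C)C(C)(C)C)[C@@H](C(=C)C(=O)OCC=C)[C@@H](O[Si](C)(C)C(C)(C)C)[C@@H]1C(C)=C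
F7 | step 14 | (1S,2R,3S,4S,5R)-3-[(tert-butyldimethylsilyl)oxy]-5-ethenyl-4-(3-hydroxyprop-1-en-2-yl)-5-methyl-2-[3-oxo-3-(prop-2-en-1-yloxy)prop-1-en-2-yl]cyclohexyl (3R)-3,4-bis[(tert-butyldimethylsilyl)oxy]-2-methylidenebutanoate | C=C[C@@]1(C)C[C@H](OC(=O)C(=C)[C@@H](O[Si](C)(C)C(C)(C)C)CO[Si](C)(C)C(C)(C)C)[C@@H](C(=C)C(=O)OCC=C)[C@@H](O[Si](C)(C)C(C)(C)C)[C@@H]1C(=C)CO
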